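**Plan**

- Numbering is that of the labdane skeleton: ring A = C1–C5 and C10, ring B = C5–C10, C4 = CMe2, CH3-20 on C10, C6 = CHOAc, C7=C8, C17 = CH2OAc on C8, C9 carries C11–C15. Ring B is a cyclohexene in which the C5–C6 edge (C6 oxygenated, so an acceptor position) faces the four-carbon arc C7–C8–C9–C10, and C5 and C10 are already spanned by the C1–C4 chain of ring A: a dienophile, a diene and a four-atom tether.
- Retrosynthesis, in order: remove the two acetates; C6–OH from a C6 ketone; cut C14=C15 and C12=C13 (two Wittig reactions on a C12 aldehyde); shift C7=C8 back to C8=C9; derive the C6 ketone from C6–CHO by loss of one carbon; then cut C5–C10 and C6–C7 together (intramolecular Diels–Alder) to an acyclic (2E)-enal carrying a 1,1,2,3-substituted diene.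
- The trienal is cut at C5=C6 (Wittig), C8–C9 (Negishi coupling), C10–CH3 (carbomagnesiation of a C9≡C10 alkyne), C1–C10 (acetylide alkylation) and C3–C4 (nitrile alkylation).
- Forward: the chain C5–C4–C3–C2–C1–C10≡C9–C11–C12 is built by two alkylations, the tetrasubstituted C9=C10 alkene and the C8(=C7H2)–C17 unit are added in one pot, rings A and B are then closed together in one step, and the endgame degrades CHO to C6=O, conjugates, builds the side chain, reduces and acetylates.
- Stereochemistry: C9=C10 geometry from hydroxyl-directed syn-carbomagnesiation; C5 and C10 (trans fusion and absolute sense) from the imidazolidinone-catalysed endo cycloaddition; C9 from protonation of a dienolate anti to CH3-20; C6 from hydride attack anti to the two syn-axial methyl groups on C4 and C10; 12E from a stabilised ylide.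

Key step: step 8

Remark: the target SMILES is read as (5R,6S,9S,10S) in the numbering above, that is, H-5 and H-9 trans to CH3-20, with the 6-acetoxy group and the C9 side chain cis to CH3-20.

**Step 1**
Reactants: 1 isobutyronitrile; 2 1,3-dibromopropane
Product: 4 5-bromo-2,2-dimethylpentanenitrile, via lithiated isobutyronitrile 3 (not isolated)
Conditions: LiN(i-Pr)2 (1.05 equiv), THF, −78 °C; then 2 (3 equiv), −78 °C → rt
Reagents that add atoms: none
Why: α-Alkylation of a nitrile anion (SN2 at a primary bromide) forms the C3–C4 bond and the quaternary C4, the excess of dibromide suppressing double alkylation; no stereocenter is formed.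

**Step 2**
Reactants: 5 but-3-yn-1-ol; 4 5-bromo-2,2-dimethylpentanenitrile
Product: 7 9-hydroxy-2,2-dimethylnon-6-ynenitrile, via dilithiated butynol 6 (not isolated)
Conditions: n-BuLi (2.1 equiv), THF, −78 → 0 °C; then DMPU, 4 (0.9 equiv), 0 °C → rt
Reagents that add atoms: none
Why: Acetylide alkylation (SN2) of the C,O-dianion forms the C1–C10 bond, the acetylide carbon being far more nucleophilic than the alkoxide and the nitrile having no α-hydrogen; no stereocenter is formed.

**Step 3**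
Reactants: 8 2-bromoprop-2-en-1-ol
Product: 9 [(2-bromoprop-2-en-1-yl)oxy](tert-butyl)diphenylsilane
Conditions: t-BuPh2SiCl, imidazole, CH2Cl2, 0 °C → rt
Reagents that add atoms: tert-butyl(chloro)diphenylsilane, CC(C)(C)[Si](Cl)(c1ccccc1)c1ccccc1
Why: Standard silylation of a primary alcohol gives the C7/C8/C17 building block with a robust protecting group on O-17.

**Step 4**
Reactants: 7 9-hydroxy-2,2-dimethylnon-6-ynenitrile; 9 [(2-bromoprop-2-en-1-yl)oxy](tert-butyl)diphenylsilane
Product: 12 (6E)-8-{[(tert-butyldiphenylsilyl)oxy]methyl}-7-(2-hydroxyethyl)-2,2,6-trimethylnona-6,8-dienenitrile, via alkenylmagnesium chelate 10 (not isolated), via alkenylzinc chloride 11 (not isolated)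
Conditions: MeMgBr (3 equiv), Fe(acac)3 (15 mol %), THF, −20 → 0 °C; then ZnCl2 (3 equiv), 0 °C; then 9 (2 equiv), Pd(PPh3)4 (5 mol %), 50 °C
Reagents that add atoms: methylmagnesium bromide, C[Mg]Br
Why: Alkoxide-directed, iron-catalysed syn-carbomagnesiation of a homopropargylic alcohol puts CH3 on the distal alkyne carbon (C10) and magnesium on the proximal one (C9, five-membered chelate), and transmetalation to zinc followed by a stereoretentive Negishi coupling with 9 should give the tetrasubstituted alkene with CH3-20 cis to the new C8 vinyl unit and the C1 chain trans to it.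

**Step 5**
Reactants: 12 (6E)-8-{[(tert-butyldiphenylsilyl)oxy]methyl}-7-(2-hydroxyethyl)-2,2,6-trimethylnona-6,8-dienenitrile
Product: 13 (6E)-7-{2-[(tert-butyldimethylsilyl)oxy]ethyl}-8-{[(tert-butyldiphenylsilyl)oxy]methyl}-2,2,6-trimethylnona-6,8-dienenitrile
Conditions: t-BuMe2SiCl, imidazole, CH2Cl2, rt
Reagents that add atoms: tert-butyl(chloro)dimethylsilane, CC(C)(C)[Si](C)(C)Cl
Why: Silylation of the primary C12 alcohol gives a group that can later be removed in the presence of the diphenylsilyl ether on O-17.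

**Step 6**
Reactants: 13 (6E)-7-{2-[(tert-butyldimethylsilyl)oxy]ethyl}-8-{[(tert-butyldiphenylsilyl)oxy]methyl}-2,2,6-trimethylnona-6,8-dienenitrile
Product: 15 (6E)-7-{2-[(tert-butyldimethylsilyl)oxy]ethyl}-8-{[(tert-butyldiphenylsilyl)oxy]methyl}-2,2,6-trimethylnona-6,8-dienal, via N-aluminoimine 14 (not isolated)
Conditions: i-Bu2AlH (1.3 equiv), PhMe, −78 → −20 °C; then aqueous potassium sodium tartrate
Reagents that add atoms: water, O
Why: Partial reduction of a nitrile by i-Bu2AlH stops at the N-alumino imine, which is hydrolysed on work-up to the non-enolisable C5 aldehyde.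

**Step 7**
Reactants: 15 (6E)-7-{2-[(tert-butyldimethylsilyl)oxy]ethyl}-8-{[(tert-butyldiphenylsilyl)oxy]methyl}-2,2,6-trimethylnona-6,8-dienal
Product: 16 (2E,8E)-9-{2-[(tert-butyldimethylsilyl)oxy]ethyl}-10-{[(tert-butyldiphenylsilyl)oxy]methyl}-4,4,8-trimethylundeca-2,8,10-trienal
Conditions: Ph3P=CHCHO (1.5 equiv), PhMe, 70 °C
Reagents that add atoms: (triphenylphosphoranylidene)acetaldehyde, O=CC=P(c1ccccc1)(c1ccccc1)c1ccccc1
Why: Wittig reaction with a stabilised ylide is E-selective and forms the C5=C6 dienophile, the hindered product enal not being expected to homologate further or to cyclise without catalyst at this temperature.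

**Step 8**
Reactants: 16 (2E,8E)-9-{2-[(tert-butyldimethylsilyl)oxy]ethyl}-10-{[(tert-butyldiphenylsilyl)oxy]methyl}-4,4,8-trimethylundeca-2,8,10-trienal
Product: 17 (1R,4aR,8aR)-4-{2-[(tert-butyldimethylsilyl)oxy]ethyl}-3-{[(tert-butyldiphenylsilyl)oxy]methyl}-4a,8,8-trimethyl-1,2,4a,5,6,7,8,8a-octahydronaphthalene-1-carbaldehyde
Conditions: (2R,5R)-5-benzyl-2-tert-butyl-3-methylimidazolidin-4-one·CF3SO3H (20 mol %), MeCN/H2O 98:2 (0.02 M), 0 → 20 °C
Reagents that add atoms: none
Why: The imidazolidinone condenses with the enal to an (E)-iminium ion whose lowered LUMO lets C5=C6 add across the C10 and C7 termini of the tethered diene in a concerted, asynchronous [4+2] cycloaddition, after which hydrolysis releases the aldehyde and the catalyst. The closest known reaction type is the amine-catalysed enantioselective type 1 intramolecular Diels–Alder reaction of (E,E)-trienals to trans-fused decalins, and the creation of an angular-methyl ring-fusion carbon from a 1,1-disubstituted diene terminus is known from thermal intramolecular Diels–Alder reactions. Ring B (C5–C6–C7–C8–C9–C10) is closed by the cycloaddition itself, and ring A (C1–C5, C10) is closed in the same event as the tether ring by the new C5–C10 bond, the C1–C4 chain folding as a chair in the endo transition state. C5 and C10 (trans ring fusion) follow from the endo transition state together with the E geometry of C9=C10 (chain outside, CH3 inside), C6 (CHO cis to H-5) follows from the E dienophile, and the absolute sense follows from the benzyl group of the (2R,5R)-catalyst, which covers the Si face at C5 so that the diene adds to the Re face. The step needs endo and facial selectivity on a crowded diene, and these are supported by the iminium geometry, the gem-dimethyl group at C4 (gem-dialkyl folding of the tether), the 2,3-disubstitution that keeps the diene close to s-cis, the absence of any other diene in the molecule and high dilution.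

**Step 9**
Reactants: 17 (1R,4aR,8aR)-4-{2-[(tert-butyldimethylsilyl)oxy]ethyl}-3-{[(tert-butyldiphenylsilyl)oxy]methyl}-4a,8,8-trimethyl-1,2,4a,5,6,7,8,8a-octahydronaphthalene-1-carbaldehyde
Product: 20 (4S,4aS,8aR)-4-{2-[(tert-butyldimethylsilyl)oxy]ethyl}-3-{[(tert-butyldiphenylsilyl)oxy]methyl}-4a,8,8-trimethyl-4a,5,6,7,8,8a-hexahydronaphthalen-1(4H)-one, via enamine 18 (not isolated), via deconjugated ketone 19 (not isolated)
Conditions: morpholine (2 equiv), 4 Å sieves, PhMe, 50 °C; then CuCl (10 mol %), O2 (1 atm), MeCN, 0 °C; then N2, DBU (0.5 equiv), CH2Cl2, 0 °C → rt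
Reagents that add atoms: dioxygen, O=O
Why: Copper-catalysed aerobic cleavage of the enamine C=C bond (oxidative deformylation of an α-branched aldehyde) gives the C6 ketone, and base then moves the C8=C9 bond into conjugation through the dienolate, the proton being expected to reach C9 on the face anti to CH3-20 so that the C9 chain ends up cis to it.

**Step 10**
Reactants: 20 (4S,4aS,8aR)-4-{2-[(tert-butyldimethylsilyl)oxy]ethyl}-3-{[(tert-butyldiphenylsilyl)oxy]methyl}-4a,8,8-trimethyl-4a,5,6,7,8,8a-hexahydronaphthalen-1(4H)-one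
Product: 21 (4S,4aS,8aR)-3-{[(tert-butyldiphenylsilyl)oxy]methyl}-4-(2-hydroxyethyl)-4a,8,8-trimethyl-4a,5,6,7,8,8a-hexahydronaphthalen-1(4H)-one
Conditions: pyridinium p-toluenesulfonate (0.2 equiv), MeOH, rt
Reagents that add atoms: none
Why: Mild acid-catalysed methanolysis cleaves the primary dimethylsilyl ether selectively, the bulkier diphenylsilyl ether on O-17 being much slower to solvolyse.

**Step 11**
Reactants: 21 (4S,4aS,8aR)-3-{[(tert-butyldiphenylsilyl)oxy]methyl}-4-(2-hydroxyethyl)-4a,8,8-trimethyl-4a,5,6,7,8,8a-hexahydronaphthalen-1(4H)-one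
Product: 22 2-[(1S,4aR,8aS)-2-{[(tert-butyldiphenylsilyl)oxy]methyl}-5,5,8a-trimethyl-4-oxo-1,4,4a,5,6,7,8,8a-octahydronaphthalen-1-yl]acetaldehyde
Conditions: 1,1,1-triacetoxy-1,1-dihydro-1,2-benziodoxol-3(1H)-one (DMP, 1.3 equiv), pyridine, CH2Cl2, 0 °C → rt
Reagents that add atoms: none
Why: Periodinane oxidation of a primary alcohol to the aldehyde is neutral and fast, so the enone and C9 are not disturbed.

**Step 12**
Reactants: 22 2-[(1S,4aR,8aS)-2-{[(tert-butyldiphenylsilyl)oxy]methyl}-5,5,8a-trimethyl-4-oxo-1,4,4a,5,6,7,8,8a-octahydronaphthalen-1-yl]acetaldehyde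
Product: 23 (2E)-4-[(1S,4aR,8aS)-2-{[(tert-butyldiphenylsilyl)oxy]methyl}-5,5,8a-trimethyl-4-oxo-1,4,4a,5,6,7,8,8a-octahydronaphthalen-1-yl]-2-methylbut-2-enal
Conditions: Ph3P=C(CH3)CHO (1.5 equiv), PhMe, 80 °C
Reagents that add atoms: 2-(triphenylphosphoranylidene)propanal, CC(C=O)=P(c1ccccc1)(c1ccccc1)c1ccccc1
Why: Wittig reaction with a stabilised ylide gives the trisubstituted C12=C13 bond with E geometry and reacts only with the aldehyde, not with the hindered C6 ketone.

**Step 13**
Reactants: 23 (2E)-4-[(1S,4aR,8aS)-2-{[(tert-butyldiphenylsilyl)oxy]methyl}-5,5,8a-trimethyl-4-oxo-1,4,4a,5,6,7,8,8a-octahydronaphthalen-1-yl]-2-methylbut-2-enal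
Product: 24 (4S,4aS,8aR)-3-{[(tert-butyldiphenylsilyl)oxy]methyl}-4a,8,8-trimethyl-4-[(2E)-3-methylpenta-2,4-dien-1-yl]-4a,5,6,7,8,8a-hexahydronaphthalen-1(4H)-one
Conditions: Ph3PCH3Br (1.2 equiv), KN(SiMe3)2 (1.1 equiv), THF, 0 °C; then 23, −78 → 0 °C
Reagents that add atoms: methyltriphenylphosphonium bromide, C[P+](c1ccccc1)(c1ccccc1)c1ccccc1.[Br-]
Why: Wittig methylenation forms C14=C15 and should be chemoselective at low temperature for the unhindered enal over the hindered, conjugated C6 ketone.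

**Step 14**
Reactants: 24 (4S,4aS,8aR)-3-{[(tert-butyldiphenylsilyl)oxy]methyl}-4a,8,8-trimethyl-4-[(2E)-3-methylpenta-2,4-dien-1-yl]-4a,5,6,7,8,8a-hexahydronaphthalen-1(4H)-one
Product: 25 (1S,4S,4aS,8aR)-3-{[(tert-butyldiphenylsilyl)oxy]methyl}-4a,8,8-trimethyl-4-[(2E)-3-methylpenta-2,4-dien-1-yl]-1,4,4a,5,6,7,8,8a-octahydronaphthalen-1-ol
Conditions: NaBH4, CeCl3·7H2O, MeOH, −40 °C
Reagents that add atoms: none
Why: Luche 1,2-reduction of the enone, with hydride entering on the face opposite the syn-axial methyl groups on C4 and C10, should give the axial C6 alcohol cis to CH3-20.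

**Step 15**
Reactants: 25 (1S,4S,4aS,8aR)-3-{[(tert-butyldiphenylsilyl)oxy]methyl}-4a,8,8-trimethyl-4-[(2E)-3-methylpenta-2,4-dien-1-yl]-1,4,4a,5,6,7,8,8a-octahydronaphthalen-1-ol
Product: 26 (1S,4S,4aS,8aR)-3-(hydroxymethyl)-4a,8,8-trimethyl-4-[(2E)-3-methylpenta-2,4-dien-1-yl]-1,4,4a,5,6,7,8,8a-octahydronaphthalen-1-ol
Conditions: Bu4NF (1.5 equiv), THF, 0 °C → rt
Reagents that add atoms: none
Why: Fluoride-induced desilylation frees the C17 hydroxyl without touching the allylic alcohol or the diene.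

**Step 16**
Reactants: 26 (1S,4S,4aS,8aR)-3-(hydroxymethyl)-4a,8,8-trimethyl-4-[(2E)-3-methylpenta-2,4-dien-1-yl]-1,4,4a,5,6,7,8,8a-octahydronaphthalen-1-ol
Product: 27 (1S,4S,4aS,8aR)-3-[(acetyloxy)methyl]-4a,8,8-trimethyl-4-[(2E)-3-methylpenta-2,4-dien-1-yl]-1,4,4a,5,6,7,8,8a-octahydronaphthalen-1-yl acetate
Conditions: Ac2O (excess), pyridine, 4-(dimethylamino)pyridine (cat.), CH2Cl2, rt → 40 °C
Reagents that add atoms: acetic anhydride, CC(=O)OC(C)=O
Why: Nucleophile-catalysed acetylation esterifies both the primary C17 and the hindered axial C6 hydroxyl with retention at C6, giving the target.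

**Compound list**

1 | isobutyronitrile | CC(C)C#N | starting material
2 | 1,3-dibromopropane | BrCCCBr | starting material
3 | 2-lithio-2-methylpropanenitrile (lithiated isobutyronitrile) | [Li]C(C)(C)C#N | intermediate (not isolated)
4 | 5-bromo-2,2-dimethylpentanenitrile | N#CC(C)(C)CCCBr | intermediate
5 | but-3-yn-1-ol | C#CCCO | starting material
6 | dilithium salt of but-3-yn-1-ol (acetylide and alkoxide) | [Li]C#CCCO[Li] | intermediate (not isolated)
7 | 9-hydroxy-2,2-dimethylnon-6-ynenitrile | N#CC(C)(C)CCCC#CCCO | intermediate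
8 | 2-bromoprop-2-en-1-ol | C=C(Br)CO | starting material
9 | [(2-bromoprop-2-en-1-yl)oxy](tert-butyl)diphenylsilane | C=C(Br)CO[Si](c1ccccc1)(c1ccccc1)C(C)(C)C | intermediate
10 | (E)-alkenylmagnesium alkoxide chelate from syn addition of CH3–Mg to 7 (CH3 on C6, Mg on C7 and on O-9 of the nonenenitrile chain) | N#CC(C)(C)CCC/C(C)=C1\CCO[Mg]1 | intermediate (not isolated)
11 | (E)-alkenylzinc chloride derived from 10 (Zn on C7, chloromagnesium alkoxide on O-9) | N#CC(C)(C)CCC/C(C)=C(\CCO[Mg]Cl)[Zn]Cl | intermediate (not isolated)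
12 | (6E)-8-{[(tert-butyldiphenylsilyl)oxy]methyl}-7-(2-hydroxyethyl)-2,2,6-trimethylnona-6,8-dienenitrile | N#CC(C)(C)CCC/C(C)=C(\CCO)C(=C)CO[Si](c1ccccc1)(c1ccccc1)C(C)(C)C | intermediate
13 | (6E)-7-{2-[(tert-butyldimethylsilyl)oxy]ethyl}-8-{[(tert-butyldiphenylsilyl)oxy]methyl}-2,2,6-trimethylnona-6,8-dienenitrile | N#CC(C)(C)CCC/C(C)=C(\CCO[Si](C)(C)C(C)(C)C)C(=C)CO[Si](c1ccccc1)(c1ccccc1)C(C)(C)C | intermediate
14 | N-(diisobutylalumanyl)imine of aldehyde 15 | CC(C)C[Al](CC(C)C)N=CC(C)(C)CCC/C(C)=C(\CCO[Si](C)(C)C(C)(C)C)C(=C)CO[Si](c1ccccc1)(c1ccccc1)C(C)(C)C | intermediate (not isolated)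
15 | (6E)-7-{2-[(tert-butyldimethylsilyl)oxy]ethyl}-8-{[(tert-butyldiphenylsilyl)oxy]methyl}-2,2,6-trimethylnona-6,8-dienal | O=CC(C)(C)CCC/C(C)=C(\CCO[Si](C)(C)C(C)(C)C)C(=C)CO[Si](c1ccccc1)(c1ccccc1)C(C)(C)C | intermediate
16 | (2E,8E)-9-{2-[(tert-butyldimethylsilyl)oxy]ethyl}-10-{[(tert-butyldiphenylsilyl)oxy]methyl}-4,4,8-trimethylundeca-2,8,10-trienal | O=C/C=C/C(C)(C)CCC/C(C)=C(\CCO[Si](C)(C)C(C)(C)C)C(=C)CO[Si](c1ccccc1)(c1ccccc1)C(C)(C)C | intermediate
17 | (1R,4aR,8aR)-4-{2-[(tert-butyldimethylsilyl)oxy]ethyl}-3-{[(tert-butyldiphenylsilyl)oxy]methyl}-4a,8,8-trimethyl-1,2,4a,5,6,7,8,8a-octahydronaphthalene-1-carbaldehyde (trans-fused; CHO cis to the ring-fusion H) | CC(C)(C)[Si](C)(C)OCCC1=C(CO[Si](c2ccccc2)(c2ccccc2)C(C)(C)C)C[C@@H](C=O)[C@@H]3C(C)(C)CCC[C@@]13C | intermediate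
18 | morpholine enamine of 17 (C6=CH–N; ring fusion as in 17; enamine geometry not fixed) | CC(C)(C)[Si](C)(C)OCCC1=C(CO[Si](c2ccccc2)(c2ccccc2)C(C)(C)C)CC(=CN4CCOCC4)[C@@H]3C(C)(C)CCC[C@@]13C | intermediate (not isolated)
19 | (4aR,8aR)-4-{2-[(tert-butyldimethylsilyl)oxy]ethyl}-3-{[(tert-butyldiphenylsilyl)oxy]methyl}-4a,8,8-trimethyl-4a,5,6,7,8,8a-hexahydronaphthalen-1(2H)-one | CC(C)(C)[Si](C)(C)OCCC1=C(CO[Si](c2ccccc2)(c2ccccc2)C(C)(C)C)CC(=O)[C@@H]3C(C)(C)CCC[C@@]13C | intermediate (not isolated)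
20 | (4S,4aS,8aR)-4-{2-[(tert-butyldimethylsilyl)oxy]ethyl}-3-{[(tert-butyldiphenylsilyl)oxy]methyl}-4a,8,8-trimethyl-4a,5,6,7,8,8a-hexahydronaphthalen-1(4H)-one | CC(C)(C)[Si](C)(C)OCC[C@@H]1C(CO[Si](c2ccccc2)(c2ccccc2)C(C)(C)C)=CC(=O)[C@@H]3C(C)(C)CCC[C@@]13C | intermediate
21 | (4S,4aS,8aR)-3-{[(tert-butyldiphenylsilyl)oxy]methyl}-4-(2-hydroxyethyl)-4a,8,8-trimethyl-4a,5,6,7,8,8a-hexahydronaphthalen-1(4H)-one | OCC[C@@H]1C(CO[Si](c2ccccc2)(c2ccccc2)C(C)(C)C)=CC(=O)[C@@H]3C(C)(C)CCC[C@@]13C | intermediate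
22 | 2-[(1S,4aR,8aS)-2-{[(tert-butyldiphenylsilyl)oxy]methyl}-5,5,8a-trimethyl-4-oxo-1,4,4a,5,6,7,8,8a-octahydronaphthalen-1-yl]acetaldehyde | O=CC[C@@H]1C(CO[Si](c2ccccc2)(c2ccccc2)C(C)(C)C)=CC(=O)[C@@H]3C(C)(C)CCC[C@@]13C | intermediate
23 | (2E)-4-[(1S,4aR,8aS)-2-{[(tert-butyldiphenylsilyl)oxy]methyl}-5,5,8a-trimethyl-4-oxo-1,4,4a,5,6,7,8,8a-octahydronaphthalen-1-yl]-2-methylbut-2-enal | O=C/C(C)=C/C[C@@H]1C(CO[Si](c2ccccc2)(c2ccccc2)C(C)(C)C)=CC(=O)[C@@H]3C(C)(C)CCC[C@@]13C | intermediate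
24 | (4S,4aS,8aR)-3-{[(tert-butyldiphenylsilyl)oxy]methyl}-4a,8,8-trimethyl-4-[(2E)-3-methylpenta-2,4-dien-1-yl]-4a,5,6,7,8,8a-hexahydronaphthalen-1(4H)-one | C=C/C(C)=C/C[C@@H]1C(CO[Si](c2ccccc2)(c2ccccc2)C(C)(C)C)=CC(=O)[C@@H]3C(C)(C)CCC[C@@]13C | intermediate
25 | (1S,4S,4aS,8aR)-3-{[(tert-butyldiphenylsilyl)oxy]methyl}-4a,8,8-trimethyl-4-[(2E)-3-methylpenta-2,4-dien-1-yl]-1,4,4a,5,6,7,8,8a-octahydronaphthalen-1-ol | C=C/C(C)=C/C[C@@H]1C(CO[Si](c2ccccc2)(c2ccccc2)C(C)(C)C)=C[C@H](O)[C@@H]3C(C)(C)CCC[C@@]13C | intermediate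
26 | (1S,4S,4aS,8aR)-3-(hydroxymethyl)-4a,8,8-trimethyl-4-[(2E)-3-methylpenta-2,4-dien-1-yl]-1,4,4a,5,6,7,8,8a-octahydronaphthalen-1-ol | C=C/C(C)=C/C[C@@H]1C(CO)=C[C@H](O)[C@@H]2C(C)(C)CCC[C@@]12C | intermediate
27 | (1S,4S,4aS,8aR)-3-[(acetyloxy)methyl]-4a,8,8-trimethyl-4-[(2E)-3-methylpenta-2,4-dien-1-yl]-1,4,4a,5,6,7,8,8a-octahydronaphthalen-1-yl acetate | C=C/C(C)=C/C[C@@H]1C(COC(C)=O)=C[C@H](OC(C)=O)[C@@H]2C(C)(C)CCC[C@@]12C | target

**Count and risks**

Total step count: 16. Longest linear sequence: 15 steps (steps 1, 2 and 4–16, from isobutyronitrile); step 3 is a one-step side branch.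

The three steps most likely to fail:

Step 8. The cycloaddition may be too slow, because its leading bond joins a neopentyl carbon (C5) to a carbon that becomes quaternary (C10). The endo preference (trans fusion) or the facial bias of the amine catalyst may erode on so substituted a diene, and an uncatalysed thermal reaction would give racemic material. The fallback replaces iminium catalysis by auxiliary control under Lewis acid activation and sets out from aldehyde 15. A Horner–Wadsworth–Emmons reaction (LiCl, i-Pr2NEt, MeCN) with diethyl {2-[(4R)-4-benzyl-2-oxo-1,3-oxazolidin-3-yl]-2-oxoethyl}phosphonate gives the (2E)-trienimide F1. Me2AlCl (1.4 equiv, CH2Cl2, −30 °C) chelates the two carbonyl groups and should induce endo cycloaddition on the face away from the benzyl group to give the trans-fused imide F2. LiBH4 (THF, MeOH, 0 °C) removes the auxiliary to give the primary alcohol F3, and oxidation with DMP brings the fallback back to the route at aldehyde 17.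

Step 4. The carbometalation may be incomplete or misdirected, methyl transfer from the excess methyl metal species may compete in the cross-coupling, the hindered alkenyl metal may transmetalate slowly, and the Grignard reagent may attack the nitrile. The fallback separates the two bond formations and changes the coupling chemistry; it sets out from alkynol 7. The same iron-catalysed carbomagnesiation is quenched with iodine to give the isolable alkenyl iodide F4. Bromide 9 is converted (t-BuLi, THF, −78 °C; then Bu3SnCl) into the stannane F5. A copper-assisted Stille coupling (Pd(PPh3)4, CuI, DMF, 60 °C) of F4 with F5 comes back to the route at dienol 12.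

Step 9. The enolisable deconjugated ketone may be over-oxidised by O2 under copper catalysis, conjugation may be incomplete, and protonation at C9 may occur on the wrong face or equilibrate on long exposure to base. The fallback replaces the aerobic cleavage by an osmylation–glycol cleavage sequence and sets out from aldehyde 17. Me3SiOSO2CF3 and Et3N (CH2Cl2, 0 °C) give the silyl enol ether F6. OsO4 (cat.) with N-methylmorpholine N-oxide (acetone/H2O) should dihydroxylate only the electron-rich enol ether, the tetrasubstituted C8=C9 bond being too hindered, to give the hydroxy aldehyde F7. NaIO4 (THF/H2O) cleaves F7 to the deconjugated ketone 19, where the fallback rejoins the route, and 19 is conjugated to 20 with DBU under N2 as in step 9.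

**Further compounds**

F1 | step 8 | (4R)-4-benzyl-3-[(2E,8E)-9-{2-[(tert-butyldimethylsilyl)oxy]ethyl}-10-{[(tert-butyldiphenylsilyl)oxy]methyl}-4,4,8-trimethylundeca-2,8,10-trienoyl]-1,3-oxazolidin-2-one | O=C(/C=C/C(C)(C)CCC/C(C)=C(\CCO[Si](C)(C)C(C)(C)C)C(=C)CO[Si](c1ccccc1)(c1ccccc1)C(C)(C)C)N1C(=O)OC[C@H]1Cc1ccccc1
F2 | step 8 | (4R)-4-benzyl-3-{[(1R,4aR,8aR)-4-{2-[(tert-butyldimethylsilyl)oxy]ethyl}-3-{[(tert-butyldiphenylsilyl)oxy]methyl}-4a,8,8-trimethyl-1,2,4a,5,6,7,8,8a-octahydronaphthalen-1-yl]carbonyl}-1,3-oxazolidin-2-one | CC(C)(C)[Si](C)(C)OCCC1=C(CO[Si](c2ccccc2)(c2ccccc2)C(C)(C)C)C[C@@H](C(=O)N4C(=O)OC[C@H]4Cc4ccccc4)[C@@H]3C(C)(C)CCC[C@@]13C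
F3 | step 8 | [(1R,4aR,8aR)-4-{2-[(tert-butyldimethylsilyl)oxy]ethyl}-3-{[(tert-butyldiphenylsilyl)oxy]methyl}-4a,8,8-trimethyl-1,2,4a,5,6,7,8,8a-octahydronaphthalen-1-yl]methanol | CC(C)(C)[Si](C)(C)OCCC1=C(CO[Si](c2ccccc2)(c2ccccc2)C(C)(C)C)C[C@@H](CO)[C@@H]3C(C)(C)CCC[C@@]13C
F4 | step 4 | (6E)-9-hydroxy-7-iodo-2,2,6-trimethylnon-6-enenitrile | N#CC(C)(C)CCC/C(C)=C(\CCO)I
F5 | step 4 | tributyl(3-{[tert-butyl(diphenyl)silyl]oxy}prop-1-en-2-yl)stannane | CCCC[Sn](CCCC)(CCCC)C(=C)CO[Si](c1ccccc1)(c1ccccc1)C(C)(C)C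
F6 | step 9 | trimethylsilyl enol ether of aldehyde 17 (C6=CH–OSiMe3; enol ether geometry not fixed) | CC(C)(C)[Si](C)(C)OCCC1=C(CO[Si](c2ccccc2)(c2ccccc2)C(C)(C)C)CC(=CO[Si](C)(C)C)[C@@H]3C(C)(C)CCC[C@@]13C
F7 | step 9 | (4aR,8aR)-4-{2-[(tert-butyldimethylsilyl)oxy]ethyl}-3-{[(tert-butyldiphenylsilyl)oxy]methyl}-1-hydroxy-4a,8,8-trimethyl-1,2,4a,5,6,7,8,8a-octahydronaphthalene-1-carbaldehyde (configuration at the carbinol carbon immaterial) | CC(C)(C)[Si](C)(C)OCCC1=C(CO[Si](c2ccccc2)(c2ccccc2)C(C)(C)C)CC(O)(C=O)[C@@H]3C(C)(C)CCC[C@@]13C
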